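**Plan**

Numbering: butenolide O1, C2(=O), C3, C4, C5; chain on C5 is C1'H2–C2'(Me)=C3'H–C4'H2OAc; chain on C3 is C1''–C5''.
Retrosynthesis: first the two O–acetyl bonds; then, in one operation, ring bond O1–C5 and chain bond C1'–C2' (giving a (2Z)-2-alkylpenta-2,4-dienoic acid and an (E)-alkenyl triflate); then C3=C4 (Z-olefination with acrolein), C3–C1'' (phosphonate alkylation) and the C5''–O bond (allylic oxidation).
Enabling feature: O1 sits on C5, which is allylic to the ring C3=C4 bond, and C1' is the next carbon. C1'=C5–C4=C3 can therefore be a 1,3-diene with the C2 carboxyl cis to C5: alkenylpalladium adds to C1' and the carboxylate closes the C5–C4–C3 allylpalladium at C5.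
Forward: the C3 side chain is oxidised and joined to a phosphonate, then Z-olefination and saponification give the diene acid; the alkenyl triflate comes from ethyl acetoacetate; the key step joins both halves and forms the only ring; double acetylation ends the route.
Stereochemistry: C3''=C4'' (E) from the E-selective SeO2 oxidation; C2'=C3' (E) from E-selective enol triflation, retained in the coupling; C3=C4 (Z) from the Ando-type olefination; C5 (S) from the chiral ligand on palladium in the key step.

Key step: step 8

Assumption: the sense of induction of the chiral phosphoramidite in step 8 cannot be predicted with certainty; the ligand antipode that delivers the (5S)-lactone is the one used.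

**Route**

Step 1
Reactants: 1 5-bromo-2-methylpent-2-ene
Product: 2 (2E)-5-bromo-2-methylpent-2-en-1-ol
Conditions: SeO2 (cat.), t-BuOOH, CH2Cl2, 0 °C to rt
Reagents that add atoms: selenium dioxide, O=[Se]=O (delivers the oxygen); tert-butyl hydroperoxide, CC(C)(C)OO (regenerates SeO2 and is the final source of the oxygen)
Why: Riley-type SeO2/t-BuOOH allylic oxidation (ene reaction, then [2,3]-sigmatropic shift) should oxidise the methyl group trans to the chain on the more substituted olefin terminus, so the new allylic alcohol is (E) and the primary bromide is untouched.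

Step 2
Reactants: 2 (2E)-5-bromo-2-methylpent-2-en-1-ol
Product: 3 (2E)-5-bromo-2-methylpent-2-en-1-yl acetate
Conditions: Ac2O, pyridine, DMAP (cat.), CH2Cl2, 0 °C to rt
Reagents that add atoms: acetic anhydride, CC(=O)OC(C)=O
Why: Standard acylation of a primary allylic alcohol; the acetate masks the hydroxyl through the two carbanion steps and is removed together with the ethyl ester in step 5.

Step 3
Reactants: 3 (2E)-5-bromo-2-methylpent-2-en-1-yl acetate; 4 ethyl 2-(diphenoxyphosphoryl)acetate
Product: 6 ethyl (5E)-7-acetoxy-2-(diphenoxyphosphoryl)-6-methylhept-5-enoate (racemic at C2), via sodium phosphonate carbanion 5 (not isolated)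
Conditions: NaH, THF, 0 °C; then 3, NaI (cat.), DMSO, 50 °C
Reagents that add atoms: none
Why: SN2 alkylation of the stabilised phosphonoacetate carbanion with the primary bromide under in-situ Finkelstein activation should be clean because the soft anion does not attack the acetate; the new C2 centre is racemic and is destroyed in step 4.

Step 4
Reactants: 6 ethyl (5E)-7-acetoxy-2-(diphenoxyphosphoryl)-6-methylhept-5-enoate; 7 acrolein (prop-2-enal)
Product: 9 ethyl (2Z)-2-[(3E)-5-acetoxy-4-methylpent-3-en-1-yl]penta-2,4-dienoate, via sodium carbanion 8 (not isolated)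
Conditions: NaH, THF, 0 °C; then 7, −78 °C to 0 °C
Reagents that add atoms: none
Why: Ando variant of the Horner–Wadsworth–Emmons olefination: the electron-poor diphenyl phosphonate makes collapse of the kinetic adduct fast and irreversible, which should give the trisubstituted (Z)-enoate with the vinyl group cis to the ester, the geometry that ring closure in step 8 needs.

Step 5
Reactants: 9 ethyl (2Z)-2-[(3E)-5-acetoxy-4-methylpent-3-en-1-yl]penta-2,4-dienoate
Product: 11 (2Z)-2-[(3E)-5-hydroxy-4-methylpent-3-en-1-yl]penta-2,4-dienoic acid, via lithium carboxylate 10 (not isolated)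
Conditions: LiOH·H2O, THF/H2O, rt; then 1 M HCl to pH 3, 0 °C
Reagents that add atoms: lithium hydroxide, [Li+].[OH-]
Why: Saponification (acyl–oxygen cleavage) should remove the ethyl ester and the acetate in one operation without touching the (Z)-diene, and cold, mild acidification gives the free hydroxy acid.

Step 6
Reactants: 12 ethyl acetoacetate (ethyl 3-oxobutanoate)
Product: 14 ethyl (2E)-3-{[(trifluoromethyl)sulfonyl]oxy}but-2-enoate, via tetramethylammonium enolate 13 (not isolated)
Conditions: Tf2O, aq. Me4NOH, hexanes, 5–10 °C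
Reagents that add atoms: trifluoromethanesulfonic anhydride, O=S(=O)(OS(=O)(=O)C(F)(F)F)C(F)(F)F
Why: Stereoselective enol triflation of a β-keto ester: with the non-coordinating tetramethylammonium counter-ion the enolate should adopt the unchelated geometry with O− trans to the ester, and O-sulfonylation fixes it as the (E)-enol triflate.

Step 7
Reactants: 14 ethyl (2E)-3-{[(trifluoromethyl)sulfonyl]oxy}but-2-enoate
Product: 16 (2E)-4-hydroxybut-2-en-2-yl trifluoromethanesulfonate, via diisobutylaluminium alkoxide 15 (not isolated)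
Conditions: i-Bu2AlH, CH2Cl2, −78 °C; aqueous Rochelle salt work-up
Reagents that add atoms: none
Why: 1,2-Reduction of the unsaturated ester to the allylic alcohol with i-Bu2AlH at −78 °C should leave the vinyl triflate and the (E) geometry untouched.

Step 8
Reactants: 11 (2Z)-2-[(3E)-5-hydroxy-4-methylpent-3-en-1-yl]penta-2,4-dienoic acid; 16 (2E)-4-hydroxybut-2-en-2-yl trifluoromethanesulfonate
Product: 18 (5S)-5-[(2E)-4-hydroxy-2-methylbut-2-en-1-yl]-3-[(3E)-5-hydroxy-4-methylpent-3-en-1-yl]furan-2(5H)-one, via potassium carboxylate 17 (not isolated)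
Conditions: Pd2(dba)3 (2.5 mol %), O,O'-(1,1'-binaphthalene-2,2'-diyl) N,N-bis(1-phenylethyl)phosphoramidite (6 mol %; the diastereomer with the axis unlike both phenylethyl centres, its enantiomer chosen for the (5S)-lactone), K2CO3, 1,4-dioxane, 50 °C
Reagents that add atoms: none
Why: Proposed new method: oxidative addition of alkenyl triflate 16 to zerovalent palladium gives a cationic (E)-alkenylpalladium species (divalent palladium) that binds carboxylate 17 through oxygen, and syn migratory insertion of the terminal double bond of the diene (future C1'=C5) places the alkenyl carbon on C1' (the new C1'–C2' bond) and palladium on C5, where it is an allyl complex over C5–C4–C3; C–O bond formation at C5 then releases the butenolide and zerovalent palladium. The closest known reaction types are the Larock heteroannulation of 1,3-dienes and the enantioselective Heck/Tsuji–Trost 1,2-carbofunctionalisation of dienes that carry a tethered N- or O-nucleophile; what is new is that the carboxylate sits on the far allyl terminus (C3), so that the lactone encloses all three allyl carbons. The ring closes by O1–C5 bond formation as a 5-exo-tet displacement of palladium at the η1-allyl carbon C5 (C–O reductive elimination from a six-membered O,C-palladacycle, the cis-migration of carboxylate known from chloride-free 1,4-diacetoxylation of dienes), which is possible only because the (2Z) geometry of 11 holds the carboxylate cis to C5. C5 is the only new stereocentre and is under catalyst control: the chiral phosphoramidite on palladium selects the face of the terminal alkene that inserts, and the carboxylate is then delivered to C5 from the palladium-bearing face. The step needs regioselective insertion at the monosubstituted terminus (which gives a stabilised allyl) rather than at the trisubstituted C3=C4 and C3''=C4'' bonds, ring closure faster than β-hydride loss from C1' (favoured by the intramolecular carboxylate and the five-membered ring), and retention of the (E)-alkenyl geometry (stereoretentive oxidative addition and insertion).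

Step 9
Reactants: 18 (5S)-5-[(2E)-4-hydroxy-2-methylbut-2-en-1-yl]-3-[(3E)-5-hydroxy-4-methylpent-3-en-1-yl]furan-2(5H)-one
Product: 19 (5S)-5-[(2E)-4-acetoxy-2-methylbut-2-en-1-yl]-3-[(3E)-5-acetoxy-4-methylpent-3-en-1-yl]furan-2(5H)-one (target)
Conditions: Ac2O, pyridine, CH2Cl2, 0 °C to rt
Reagents that add atoms: acetic anhydride, CC(=O)OC(C)=O
Why: Acylation of both primary allylic alcohols; omitting DMAP and keeping the temperature low should keep the base-sensitive C5–H of the butenolide from epimerising.

**Compound list**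

1 | 5-bromo-2-methylpent-2-ene | CC(C)=CCCBr | starting material
2 | (2E)-5-bromo-2-methylpent-2-en-1-ol | OC/C(C)=C/CCBr | intermediate
3 | (2E)-5-bromo-2-methylpent-2-en-1-yl acetate | CC(=O)OC/C(C)=C/CCBr | intermediate
4 | ethyl 2-(diphenoxyphosphoryl)acetate | CCOC(=O)CP(=O)(Oc1ccccc1)Oc1ccccc1 | starting material
5 | sodium carbanion of ethyl 2-(diphenoxyphosphoryl)acetate | [Na+].CCOC(=O)[CH-]P(=O)(Oc1ccccc1)Oc1ccccc1 | intermediate
6 | ethyl (5E)-7-acetoxy-2-(diphenoxyphosphoryl)-6-methylhept-5-enoate (racemic) | CCOC(=O)C(CC/C=C(\C)COC(C)=O)P(=O)(Oc1ccccc1)Oc1ccccc1 | intermediate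
7 | acrolein | C=CC=O | starting material
8 | sodium carbanion of 6 | [Na+].CCOC(=O)[C-](CC/C=C(\C)COC(C)=O)P(=O)(Oc1ccccc1)Oc1ccccc1 | intermediate
9 | ethyl (2Z)-2-[(3E)-5-acetoxy-4-methylpent-3-en-1-yl]penta-2,4-dienoate | C=C/C=C(/CC/C=C(\C)COC(C)=O)C(=O)OCC | intermediate
10 | lithium (2Z)-2-[(3E)-5-hydroxy-4-methylpent-3-en-1-yl]penta-2,4-dienoate | [Li+].C=C/C=C(/CC/C=C(\C)CO)C(=O)[O-] | intermediate
11 | (2Z)-2-[(3E)-5-hydroxy-4-methylpent-3-en-1-yl]penta-2,4-dienoic acid | C=C/C=C(/CC/C=C(\C)CO)C(=O)O | intermediate
12 | ethyl acetoacetate | CCOC(=O)CC(C)=O | starting material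
13 | tetramethylammonium (E)-enolate of ethyl acetoacetate | C[N+](C)(C)C.CCOC(=O)/C=C(\C)[O-] | intermediate
14 | ethyl (2E)-3-{[(trifluoromethyl)sulfonyl]oxy}but-2-enoate | CCOC(=O)/C=C(\C)OS(=O)(=O)C(F)(F)F | intermediate
15 | diisobutylaluminium (2E)-3-{[(trifluoromethyl)sulfonyl]oxy}but-2-en-1-olate | CC(C)C[Al](CC(C)C)OC/C=C(\C)OS(=O)(=O)C(F)(F)F | intermediate
16 | (2E)-4-hydroxybut-2-en-2-yl trifluoromethanesulfonate | OC/C=C(\C)OS(=O)(=O)C(F)(F)F | intermediate
17 | potassium (2Z)-2-[(3E)-5-hydroxy-4-methylpent-3-en-1-yl]penta-2,4-dienoate | [K+].C=C/C=C(/CC/C=C(\C)CO)C(=O)[O-] | intermediate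
18 | (5S)-5-[(2E)-4-hydroxy-2-methylbut-2-en-1-yl]-3-[(3E)-5-hydroxy-4-methylpent-3-en-1-yl]furan-2(5H)-one | OC/C=C(\C)C[C@H]1C=C(CC/C=C(\C)CO)C(=O)O1 | intermediate
19 | (5S)-5-[(2E)-4-acetoxy-2-methylbut-2-en-1-yl]-3-[(3E)-5-acetoxy-4-methylpent-3-en-1-yl]furan-2(5H)-one | CC(=O)OC/C=C(\C)C[C@H]1C=C(CC/C=C(\C)COC(C)=O)C(=O)O1 | target

**Step count**

Total: 9 steps. Longest linear sequence: 7 steps (steps 1–5, 8, 9).

**Steps most likely to fail**

1. Step 8. The allylpalladium intermediate may lose a β-hydrogen from C1' faster than the carboxylate closes onto C5 (Heck-type polyene formation). Facial selection at insertion may also be poor, or the allylic lactone may re-ionise and erode the enantiomeric purity.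
The fallback uses known chemistry only, sets out from 16 and 6 (as its anion 8) and returns to the route at 19. Hydroboration of commercial acrolein diethyl acetal with 9-BBN-H gives 9-(3,3-diethoxypropyl)-9-borabicyclo[3.3.1]nonane F1. Its B-alkyl Suzuki–Miyaura coupling with 16 (PdCl2(dppf), K3PO4, THF/DMF/H2O) makes the same C1'–C2' bond and gives (2E)-6,6-diethoxy-3-methylhex-2-en-1-ol F2. Acetylation (Ac2O, pyridine) gives (2E)-6,6-diethoxy-3-methylhex-2-en-1-yl acetate F3, and acetal hydrolysis (aq. AcOH, THF) gives (2E)-3-methyl-6-oxohex-2-en-1-yl acetate F4. D-Proline-catalysed α-aminoxylation with nitrosobenzene sets the future C5 and gives (2E,5S)-5-(anilinooxy)-3-methyl-6-oxohex-2-en-1-yl acetate F5. Without isolation this is olefinated with carbanion 8 under the conditions of step 4 to ethyl (2Z,4S,6E)-8-acetoxy-2-[(3E)-5-acetoxy-4-methylpent-3-en-1-yl]-4-(anilinooxy)-6-methylocta-2,6-dienoate F6. Reductive N–O cleavage (Zn, AcOH, THF) gives ethyl (2Z,4S,6E)-8-acetoxy-2-[(3E)-5-acetoxy-4-methylpent-3-en-1-yl]-4-hydroxy-6-methylocta-2,6-dienoate F7, whose hydroxyl should lactonise onto the cis ester to give 19 directly.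

2. Step 4. The olefination may give incomplete (Z)-selectivity, and acrolein may polymerise or take up the carbanion in a conjugate addition under the basic conditions.
The fallback sets out from 6 and 7 and returns at 9. Conjugate addition of benzeneselenol to 7 gives 3-(phenylselanyl)propanal F8, a saturated aldehyde that should behave normally in the Ando-type olefination with carbanion 8. This gives ethyl (2Z)-2-[(3E)-5-acetoxy-4-methylpent-3-en-1-yl]-5-(phenylselanyl)pent-2-enoate F9, from which any (E)-isomer can be removed at this stage. Oxidation with H2O2 (pyridine, CH2Cl2, 0 °C) gives ethyl (2Z)-2-[(3E)-5-acetoxy-4-methylpent-3-en-1-yl]-5-(benzeneseleninyl)pent-2-enoate F10, whose syn-elimination unveils the terminal double bond and gives 9.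

3. Step 3. The homoallylic bromide may undergo E2 elimination to the conjugated diene, or the phosphonate may be alkylated twice.
The fallback sets out from 3, returns at 11, replaces steps 3–5 and holds the (Z) geometry in a temporary six-membered lactone. Commercial 5,6-dihydro-2H-pyran-2-one is α-iodinated (I2, pyridine, CH2Cl2) to 3-iodo-5,6-dihydro-2H-pyran-2-one F11. Bromide 3 is converted (Zn dust, LiCl, THF, 50 °C) into [(3E)-5-acetoxy-4-methylpent-3-en-1-yl]zinc bromide F12. Negishi coupling of F11 and F12 (PdCl2(dppf), THF, rt) gives 3-[(3E)-5-acetoxy-4-methylpent-3-en-1-yl]-5,6-dihydro-2H-pyran-2-one F13. KOt-Bu in THF at 0 °C removes a ring C5 proton and expels the carboxylate (E1cB ring opening, the ring having fixed the (Z) geometry) to give potassium (2Z)-2-[(3E)-5-acetoxy-4-methylpent-3-en-1-yl]penta-2,4-dienoate F14. Aqueous LiOH then cleaves the acetate and acidification gives 11.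

**Further compounds**

F1 | step 8 | 9-(3,3-diethoxypropyl)-9-borabicyclo[3.3.1]nonane | CCOC(CCB1C2CCCC1CCC2)OCC
F2 | step 8 | (2E)-6,6-diethoxy-3-methylhex-2-en-1-ol | OC/C=C(\C)CCC(OCC)OCC
F3 | step 8 | (2E)-6,6-diethoxy-3-methylhex-2-en-1-yl acetate | CC(=O)OC/C=C(\C)CCC(OCC)OCC
F4 | step 8 | (2E)-3-methyl-6-oxohex-2-en-1-yl acetate | CC(=O)OC/C=C(\C)CCC=O
F5 | step 8 | (2E,5S)-5-(anilinooxy)-3-methyl-6-oxohex-2-en-1-yl acetate | CC(=O)OC/C=C(\C)C[C@H](ONc1ccccc1)C=O
F6 | step 8 | ethyl (2Z,4S,6E)-8-acetoxy-2-[(3E)-5-acetoxy-4-methylpent-3-en-1-yl]-4-(anilinooxy)-6-methylocta-2,6-dienoate | CC(=O)OC/C=C(\C)C[C@H](ONc1ccccc1)/C=C(/CC/C=C(\C)COC(C)=O)C(=O)OCC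
F7 | step 8 | ethyl (2Z,4S,6E)-8-acetoxy-2-[(3E)-5-acetoxy-4-methylpent-3-en-1-yl]-4-hydroxy-6-methylocta-2,6-dienoate | CC(=O)OC/C=C(\C)C[C@H](O)/C=C(/CC/C=C(\C)COC(C)=O)C(=O)OCC
F8 | step 4 | 3-(phenylselanyl)propanal | O=CCC[Se]c1ccccc1
F9 | step 4 | ethyl (2Z)-2-[(3E)-5-acetoxy-4-methylpent-3-en-1-yl]-5-(phenylselanyl)pent-2-enoate | CCOC(=O)/C(CC/C=C(\C)COC(C)=O)=C\CC[Se]c1ccccc1
F10 | step 4 | ethyl (2Z)-2-[(3E)-5-acetoxy-4-methylpent-3-en-1-yl]-5-(benzeneseleninyl)pent-2-enoate | CCOC(=O)/C(CC/C=C(\C)COC(C)=O)=C\CC[Se](=O)c1ccccc1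
F11 | step 3 | 3-iodo-5,6-dihydro-2H-pyran-2-one | O=C1OCCC=C1I
F12 | step 3 | [(3E)-5-acetoxy-4-methylpent-3-en-1-yl]zinc bromide | CC(=O)OC/C(C)=C/CC[Zn]Br
F13 | step 3 | 3-[(3E)-5-acetoxy-4-methylpent-3-en-1-yl]-5,6-dihydro-2H-pyran-2-one | CC(=O)OC/C(C)=C/CCC1=CCCOC1=O
F14 | step 3 | potassium (2Z)-2-[(3E)-5-acetoxy-4-methylpent-3-en-1-yl]penta-2,4-dienoate | [K+].C=C/C=C(/CC/C=C(\C)COC(C)=O)C(=O)[O-]
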